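All runs stem from a simulated flask on assumed constants, and the scatter is random.

Begin with the constants: the loading of free enzyme and the impurity are charged alike in the delta and beta runs, so beta, with twice the substrate at a lower temperature, also holds twice the free enzyme against the same impurity.

| flask | substrate | free enzyme | impurity | temperature | remark | time |
|---|---|---|---|---|---|---|
| delta | 0.089 M | 7.5 × 10⁻⁴ mol% | 0.77 µM | 30 °C | the very flask that is asked about, followed so far |  |
| beta | 0.18 M | 7.5 × 10⁻⁴ mol% | 0.77 µM | 15 °C | run made earlier |  |
| flask | 0.089 M | 7.5 × 10⁻⁴ mol% | 0.77 µM | 30 °C |  | 2.5 d |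

| run | time / d | product / % | substrate / % |
|---|---|---|---|
| delta | 0.208 | 18.6 | 78.7 |
| delta | 0.625 | 23.6 | 76.4 |
| delta | 1.25 | 23.2 | 78.0 |
| delta | 1.67 | 22.6 | 77.0 |
| delta | 2.50 | 21.6 | 79.3 |
| beta | 1.04 | 67.0 | 32.9 |
| beta | 2.00 | 99.0 | 1.4 |
| beta | 4.00 | 100.4 | 0 |
| beta | 5.00 | 100.8 | 0 |

(scatter of a reading: 1 percentage point)

- dusk: change nothing and wait 30 h more
- autumn: at 2.5 d raise the temperature by 25 K, then wait 30 h
- dawn: at 2.5 d take out 90% of the product then present, then wait 30 h
- spring: at 2.5 d add free enzyme, 100% of the amount charged, then wait 30 h

- product taken out counts as made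
- the earlier runs were read with a standard deviation of 1 percentage point
- additions bring no volume worth counting

- product, in percent of the substrate first charged, at 2.5 d
- the option that brings most further product ("none" if no option brings more than 2 percentage points) (dusk / autumn / dawn / spring / none)
- product present, with what was taken out counted in, in percent of the substrate first charged, after autumn
- product present, with what was taken out counted in, in percent of the substrate first charged, after spring

Read the delta table down its product column: 18.6% at 0.208 d, 23.6% at 0.625 d, then 21.6% at 2.50 d, with substrate still at 79.3% of the charge. Then read the beta column, which passes that level and ends at 100.8%, so treat the delta stop as a loss of catalyst, not as the end of the substrate.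

Freeze the impurity as a fixed titre, one impurity taking out one free enzyme, and reckon the flask's cover of 0.867, the moles of free enzyme charged per mole of impurity charged, against 1.75 in beta. Below one, the flask charges less free enzyme than impurity, so my reckoning leaves the flask 13.3% of its impurity and no free enzyme. Expect dusk, autumn and dawn to add nothing, while the spring dose, set against that leftover, has a cover of 6.51.

The cover gives no percentage, but the forecast does: 22.6% now, 22.6% after autumn, 99% after spring, and spring as best, on the grounds of “a stoichiometric poison”.

The flask gives 23.0% now, 23.0% after autumn and >99.9% after spring, and the best option is spring, with 77 percentage points further against 0 points for dusk, 0 points for autumn and 0 points for dawn.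

    free enzyme → unfolded enzyme (k = 8.45 × 10⁻⁶ min⁻¹, Ea = 190 kJ mol⁻¹)
    substrate + free enzyme → product + free enzyme, rate k2*[substrate]*[free enzyme]/(1 + ([substrate]/Km2) + ([substrate]/Ksi2)^2) (0.242 M, 0.0746 M, k = 11300 M⁻¹ min⁻¹, Ea = 44.0 kJ mol⁻¹)
    free enzyme + impurity → spent catalyst (k = 35800 M⁻¹ min⁻¹, Ea = 40.0 kJ mol⁻¹)
    (constants at 30 °C)

Substrate turned into product while free enzyme lasted, half of that turnover being done by 0.0590 d. At 0.250 d the flask held 4.60% free enzyme and 95.3% spent catalyst, and at 2.50 d it held 0% free enzyme beside 77.0% substrate and 13% impurity. So this flask, at a cover of 0.867, has stalled with 77.0% of its substrate still free: dose it.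

Take the neighbour charged at 0.0013 mol%: its cover is 1.50, above one, which puts 66.7% of its catalyst down as spent. Computed, that neighbour ends with 66.6% spent catalyst, 32.4% free enzyme, 1.02% unfolded enzyme, 0% impurity and >99.9% product.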